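All runs were generated by integration with made-up constants; scatter was added.

**The ratio.** The ratio that matters is φ = 0.321, the share of target in what has left the substrate, as read at the last reading of the green run. We take it that the catalyst turns substrate into target, that target passes reversibly into isomer of the product B, and that the other conformer leads on to isomer of the product A. Since isomer of the product A is not read, φ counts it in what has left.

common to all: catalyst 5 mol%; temperature 35 °C
- green: substrate 0.060 M; other conformer 0.50 equiv; the very flask that is asked about, followed so far
- teal: substrate 0.12 M; other conformer 0.50 equiv; run made earlier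
- flask: substrate 0.060 M; other conformer 0.500 equiv; time 2.0 d

| run | time / h | target / % | substrate / % |
|---|---|---|---|
| green | 2.50 | 14.2 | 82.3 |
| green | 8.00 | 27.8 | 57.0 |
| green | 15.0 | 32.2 | 35.0 |
| green | 20.0 | 32.7 | 25.3 |
| green | 30.0 | 30.2 | 11.3 |
| green | 40.0 | 30.7 | 5.9 |
| green | 50.0 | 31.0 | 3.4 |
| teal | 0.250 | 2.4 | 91.8 |
| teal | 0.417 | 4.9 | 92.3 |
| teal | 0.667 | 7.8 | 90.0 |
| teal | 1.00 | 11.7 | 85.5 |
| teal | 1.50 | 16.0 | 79.9 |
| teal | 2.50 | 24.7 | 69.8 |
| teal | 4.00 | 32.5 | 56.4 |

(readings scatter by 0.5 percentage points)

- noon: at 2.0 d add catalyst, 100 % of the amount charged, then wait 50 h
- dusk: change nothing and wait 50 h more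
- midnight: at 2.0 d raise the temperature by 20 K, then wait 50 h
- autumn: at 2.0 d take out 90 % of the target then present, then wait 50 h

- target, in percent of the substrate and other conformer together first charged, at 2.0 d
- the option that brings most further target ("none" if no option brings more than 2 percentage points) (noon / dusk / midnight / autumn / none)
- target present, with what was taken out counted in, in percent of the substrate and other conformer together first charged, after noon
- target present, with what was taken out counted in, in percent of the substrate and other conformer together first charged, after autumn

- what is taken out of target is counted as made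
- the earlier runs were read with a standard deviation of 0.5 percentage points
- what may be going on: substrate <-> other conformer; substrate + catalyst -> catalyst + target; catalyst + other conformer -> catalyst + isomer of the product A; target <-> isomer of the product B
- the earlier runs do not show what temperature does; that part of a forecast is a guess
- additions bring no volume worth counting

**Both ends.** Early on, φ does not hold. In the teal run at 4.00 h, target reads 32.5 %, more than the 14.0 % that φ allows. Late on, the green run approaches what chemists call thermodynamic control, and we want a time for that approach. In the green run, target's excess over φ falls from 8.7 percentage points at 20.0 h to 1.7 points at 30.0 h. That is a time constant τ of about 6.19 h, a reading that carries the scatter, and it is shorter than the wait of 50 h.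

**Our reckoning.** Substrate in the green run falls at 0.0671 h⁻¹, so 3.89 % remains at 2.0 d, and φ gives 30.8 % of target. Noon and dusk can convert this remainder, worth 1.2 points of target, less than the 2 points required. Autumn removes 27.8 %, and φ then applies to what stays, for a total of 50.9 %. Midnight changes φ by an amount the readings do not show; it passes autumn if the hotter share reaches about 50.9 %. We name autumn and leave midnight as a guess.

**The result.** The forecast gives 31 %, 31.5 % after noon and 50 % after autumn, below our figure, and names autumn, saying of noon and dusk “because the equilibrium takes most of it”. The simulation gives 30.0 %, 29.1 % after noon and 48.0 % after autumn, and the best option is midnight, with a gain of 38 points against 18 points for autumn.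

    substrate ⇌ other conformer (K = 0.00650, k = 1.90 × 10⁻⁵ s⁻¹, Ea = 111 kJ mol⁻¹, ΔH = −26.0 kJ mol⁻¹)
    substrate + catalyst → catalyst + target (k = 0.00630 L mol⁻¹ s⁻¹, Ea = 71.0 kJ mol⁻¹)
    catalyst + other conformer → catalyst + isomer of the product A (k = 0.0300 L mol⁻¹ s⁻¹, Ea = 44.0 kJ mol⁻¹)
    target ⇌ isomer of the product B (K = 2.30, k = 3.00 × 10⁻⁵ s⁻¹, Ea = 109 kJ mol⁻¹, ΔH = −72.0 kJ mol⁻¹)
    (constants at 35 °C)

**What stands.** Target and isomer of the product B relax with a half-life of 4.47 h, both ways together, short against the 2.0 d of the green flask. At 48.0 h, that flask holds 30.0 % of target with 3.48 % of substrate, and φ applied to what has left the substrate gives 31.0 %. In a neighbour flask with 0.024 M of substrate, at the same time, φ applied to the 74.0 % that has left the substrate gives 23.7 %, and that neighbour holds 25.5 % of target.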